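The route rests on cutting the C2–C3 bond of the dihydrofuran (ring F: O1, C2, C3, C3a, C7a). The feature exploited is that C2 is a benzylic ether carbon while C3 is attached to C3a, the nucleophilic enol-ether carbon of the styrylpyranone. A pyranon-3-yl diazoacetate carrying the catechol benzyl group on its 4-oxygen (15, tert-butyl ester, four TBS ethers) therefore closes ring F by 1,5 C–H insertion of a rhodium carbene. One operation forms the bond, the ring and both stereocentres: the chiral dirhodium carboxylate fixes C2 and base equilibration makes C3 trans. The ester carbon later becomes C6 of the pendant hydroxypyranone.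

Key step: step 9

Abbreviations: TBS = tert-butyldimethylsilyl; Ar = 3,4-bis(tert-butyldimethylsilyloxy)phenyl; Rh2(PTTL)4 = dirhodium tetrakis[N-phthaloyl-tert-leucinate], a divalent rhodium carboxylate. Atom labels O1 to C7a are those of the furo[3,2-c]pyran core.

Assumption: Rh2(PTTL)4 is used as the antipode that leads to 2S; the facial sense on a pyranonyl carbene has to be confirmed on the first run.

Assumption: the bis-silyl diene 4 is drawn as its Z ketene acetal; this geometry is lost in step 2, so either isomer or a mixture serves.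

Step 1
Reactants: 1 caffeic acid
Product: 3 (E)-3-Ar-prop-2-enoic acid, via silyl ester 2 (not isolated)
Conditions: TBSCl (3.5 equiv), imidazole, DMF, rt; then AcOH–THF–H2O (3:1:1), rt
Reagents that add atoms: tert-butyldimethylsilyl chloride, CC(C)(C)[Si](C)(C)Cl
Why: Imidazole-promoted silylation caps both phenols and the acid, and aqueous acetic acid then hydrolyses only the silyl ester because acyloxysilanes are far more labile than aryl silyl ethers (silyl protection followed by selective silyl ester hydrolysis).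

Step 2
Reactants: 3 (E)-3-Ar-prop-2-enoic acid; 4 (1Z)-1-methoxy-1,3-bis(trimethylsilyloxy)buta-1,3-diene
Product: 7 methyl (E)-7-Ar-3,5-dioxohept-6-enoate, via acid chloride 5 (not isolated), via silyl ketene acetal 6 (not isolated)
Conditions: (COCl)2, DMF (cat.), CH2Cl2, 0 °C to rt, evaporate; then 4 (1.5 equiv), CH2Cl2, −78 °C to rt; sat. aq. NH4Cl work-up
Reagents that add atoms: none
Why: In this uncatalysed acylation of a 1,3-bis(silyl enol ether) by an acid chloride (Mukaiyama-type Claisen condensation) the terminal CH2 of the diene attacks the acyl chloride, chlorotrimethylsilane is lost and work-up hydrolyses the remaining silyl ketene acetal to the 3,5-dioxo ester, all without base, so the aryl silyl ethers and the E alkene are untouched.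

Step 3
Reactants: 7 methyl (E)-7-Ar-3,5-dioxohept-6-enoate
Product: 8 6-[(E)-2-Ar-ethenyl]-4-hydroxy-2H-pyran-2-one (bis-TBS hispidin)
Conditions: DBU (1.0 equiv), 4 Å molecular sieves, PhMe, rt to 50 °C; cold aq. citric acid work-up
Reagents that add atoms: none
Why: In this DBU-promoted lactonisation of a 3,5-dioxo ester the enolate oxygen of the C5 ketone attacks the methyl ester (6-exo-trig) and loss of methanol gives the 4-hydroxy-2-pyranone, whose acidity ties up the DBU as its salt while the sieves take up methanol, which keeps methoxide away from the aryl silyl ethers.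

Step 4
Reactants: 8 6-[(E)-2-Ar-ethenyl]-4-hydroxy-2H-pyran-2-one
Product: 9 6-[(E)-2-Ar-ethenyl]-4-hydroxy-3-iodo-2H-pyran-2-one
Conditions: NIS (1.05 equiv), CH2Cl2, 0 °C, dark
Reagents that add atoms: N-iodosuccinimide, O=C1CCC(=O)N1I
Why: C3 of a 4-hydroxy-2-pyranone is the carbon of a cyclic 1,3-dicarbonyl enol and is by far the most nucleophilic site, so neutral electrophilic iodination should spare the silyloxyarene and the alkene.

Step 5
Reactants: 10 3,4-dihydroxybenzaldehyde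
Product: 11 3,4-bis(tert-butyldimethylsilyloxy)benzaldehyde
Conditions: TBSCl (2.5 equiv), imidazole, DMF, rt
Reagents that add atoms: tert-butyldimethylsilyl chloride, CC(C)(C)[Si](C)(C)Cl
Why: Standard imidazole-promoted silylation of both phenols, to which the aldehyde is inert.

Step 6
Reactants: 11 3,4-bis(tert-butyldimethylsilyloxy)benzaldehyde
Product: 12 [3,4-bis(tert-butyldimethylsilyloxy)phenyl]methanol
Conditions: NaBH4, MeOH–THF, 0 °C
Reagents that add atoms: none
Why: Borohydride reduction of an aromatic aldehyde is fast at 0 °C, so the aryl silyl ethers see methoxide only briefly.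

Step 7
Reactants: 9 6-[(E)-2-Ar-ethenyl]-4-hydroxy-3-iodo-2H-pyran-2-one; 12 [3,4-bis(tert-butyldimethylsilyloxy)phenyl]methanol
Product: 13 4-(Ar-methoxy)-6-[(E)-2-Ar-ethenyl]-3-iodo-2H-pyran-2-one
Conditions: PPh3, DIAD, THF, 0 °C to rt
Reagents that add atoms: none
Why: In this Mitsunobu reaction the strongly acidic 4-hydroxyl (a vinylogous acid) is alkylated on oxygen by the activated primary benzylic alcohol, attack through O4 being the normal course for 4-hydroxy-2-pyranones and C-alkylation being blocked by iodine.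

Step 8
Reactants: 13 4-(Ar-methoxy)-6-[(E)-2-Ar-ethenyl]-3-iodo-2H-pyran-2-one; 14 tert-butyl diazoacetate
Product: 15 tert-butyl 2-diazo-2-[4-(Ar-methoxy)-6-[(E)-2-Ar-ethenyl]-2-oxo-2H-pyran-3-yl]acetate
Conditions: Pd(PPh3)4 (10 mol %), Ag2CO3 (0.5 equiv), Et3N (1.3 equiv), PhMe, rt, dark
Reagents that add atoms: none
Why: Palladium-catalysed cross-coupling of an aryl or vinyl iodide with the C–H bond of a diazoacetate, in which zerovalent palladium adds to the activated C3–I bond, silver and amine deliver the diazoacetate carbon, and reductive elimination at room temperature keeps the diazo group intact.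

Step 9
Reactants: 15 tert-butyl 2-diazo-2-[4-(Ar-methoxy)-6-[(E)-2-Ar-ethenyl]-2-oxo-2H-pyran-3-yl]acetate
Product: 17 tert-butyl (2S,3S)-2-Ar-6-[(E)-2-Ar-ethenyl]-4-oxo-2,3-dihydro-4H-furo[3,2-c]pyran-3-carboxylate (trans ester), via cis ester 16 (not isolated)
Conditions: Rh2(PTTL)4 (2 mol %, using the enantiomer that gives 2S), PhMe (0.01 M, slow addition of 15), −60 to 0 °C; then DBU (0.5 equiv), dry, rt
Reagents that add atoms: none
Why: Dirhodium-catalysed loss of dinitrogen from 15 gives a rhodium carbene flanked by the ester acceptor and by C3a, the enol-ether donor carbon of the pyranone, and this carbene takes the benzylic hydrogen with hydride-transfer character while forming C2–C3 in one concerted three-centre event, the known behaviour of ortho-benzyloxy aryldiazoacetates, which give cis 2-aryl-2,3-dihydrobenzofuran-3-carboxylates with chiral dirhodium carboxylates. Ring F closes as a 1,5-insertion in which the carbene carbon, C3a, C7a, O1 and the benzylic carbon become the five ring atoms. C2 is set by the catalyst, whose phthalimido-tert-leucinate pocket selects one of the two enantiotopic benzylic hydrogens, and the cis ester 16 is the kinetic product. C3 is then set by thermodynamic control, DBU reversibly removing the C3 proton next to the ester until aryl and ester are trans, with C2 untouched. The step needs site selectivity, which the substrate secures because only the benzylic ether C–H is five atoms from the carbene and activated by O1 and a para-silyloxy arene, the trans-styryl alkene being out of intramolecular reach and shielded from intermolecular attack by dilution. It also needs ring F to survive the base, which is favoured because expulsion of O1 from the ester enolate would be the reverse of a 5-endo-trig closure with poor orbital overlap.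

Step 10
Reactants: 17 tert-butyl (2S,3S)-2-Ar-6-[(E)-2-Ar-ethenyl]-4-oxo-2,3-dihydro-4H-furo[3,2-c]pyran-3-carboxylate
Product: 18 (2S,3S)-2-Ar-6-[(E)-2-Ar-ethenyl]-4-oxo-2,3-dihydro-4H-furo[3,2-c]pyran-3-carboxylic acid
Conditions: TFA–CH2Cl2 (1:4), 0 °C; evaporate from PhMe
Reagents that add atoms: none
Why: Acidolysis of the tert-butyl ester releases isobutene while aryl TBS ethers withstand cold trifluoroacetic acid, and any reversible ionisation at C2 can only return the more stable trans isomer because C3 is not touched.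

Step 11
Reactants: 18 (2S,3S)-2-Ar-6-[(E)-2-Ar-ethenyl]-4-oxo-2,3-dihydro-4H-furo[3,2-c]pyran-3-carboxylic acid; 19 2,2,6-trimethyl-4H-1,3-dioxin-4-one
Product: 22 6-{2-[(2S,3S)-2-Ar-6-[(E)-2-Ar-ethenyl]-4-oxo-2,3-dihydro-4H-furo[3,2-c]pyran-3-yl]-2-oxoethyl}-2,2-dimethyl-4H-1,3-dioxin-4-one, via acid chloride 20 (not isolated), via lithium dienolate 21 (not isolated)
Conditions: 1-chloro-N,N,2-trimethylprop-1-en-1-amine, CH2Cl2, 0 °C; then add to 19 (2.2 equiv) and LiN(SiMe3)2 (2.2 equiv), THF, −78 °C; AcOH quench at −78 °C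
Reagents that add atoms: none
Why: The alpha-chloroenamine makes the acid chloride without base or HCl, and the chloride then C-acylates the gamma-carbon of the lithium dienolate at low temperature (vinylogous Claisen-type acylation), a second equivalent of dienolate taking up the proton of the doubly activated methylene so that the product rests as its enolate and the C3 hydrogen is protected.

Step 12
Reactants: 22 6-{2-[(2S,3S)-2-Ar-6-[(E)-2-Ar-ethenyl]-4-oxo-2,3-dihydro-4H-furo[3,2-c]pyran-3-yl]-2-oxoethyl}-2,2-dimethyl-4H-1,3-dioxin-4-one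
Product: 24 (2S,3S)-2-Ar-6-[(E)-2-Ar-ethenyl]-3-(4-hydroxy-2-oxo-2H-pyran-6-yl)-2,3-dihydro-4H-furo[3,2-c]pyran-4-one (tetrakis-TBS hypholomine B), via acylketene 23 (not isolated)
Conditions: PhMe, 110 °C
Reagents that add atoms: none
Why: Neutral dioxinone thermolysis expels acetone by retro-[4+2] cleavage, and the acylketene lactonises through the ketone enol to the pendant 4-hydroxy-2-pyranone without base, so C2 and C3 are not disturbed.

Step 13
Reactants: 24 (2S,3S)-2-Ar-6-[(E)-2-Ar-ethenyl]-3-(4-hydroxy-2-oxo-2H-pyran-6-yl)-2,3-dihydro-4H-furo[3,2-c]pyran-4-one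
Product: 25 hypholomine B, (2S,3S)-2-(3,4-dihydroxyphenyl)-6-[(E)-2-(3,4-dihydroxyphenyl)ethenyl]-3-(4-hydroxy-2-oxo-2H-pyran-6-yl)-2,3-dihydro-4H-furo[3,2-c]pyran-4-one
Conditions: HF·pyridine, pyridine–THF, 0 °C to rt, argon; Me3SiOMe quench, evaporate
Reagents that add atoms: none
Why: Buffered fluoride cleaves the four aryl silyl ethers under weakly acidic conditions, which avoids the phenoxide and quinone methide chemistry that could open ring F at C2.

Compound list
1 | caffeic acid | OC(=O)/C=C/c1ccc(O)c(O)c1 | starting material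
2 | tert-butyldimethylsilyl (E)-3-[3,4-bis(tert-butyldimethylsilyloxy)phenyl]prop-2-enoate | CC(C)(C)[Si](C)(C)OC(=O)/C=C/c1ccc(O[Si](C)(C)C(C)(C)C)c(O[Si](C)(C)C(C)(C)C)c1 | intermediate
3 | (E)-3-[3,4-bis(tert-butyldimethylsilyloxy)phenyl]prop-2-enoic acid | OC(=O)/C=C/c1ccc(O[Si](C)(C)C(C)(C)C)c(O[Si](C)(C)C(C)(C)C)c1 | intermediate
4 | (1Z)-1-methoxy-1,3-bis(trimethylsilyloxy)buta-1,3-diene | CO/C(O[Si](C)(C)C)=C/C(=C)O[Si](C)(C)C | starting material
5 | (E)-3-[3,4-bis(tert-butyldimethylsilyloxy)phenyl]prop-2-enoyl chloride | ClC(=O)/C=C/c1ccc(O[Si](C)(C)C(C)(C)C)c(O[Si](C)(C)C(C)(C)C)c1 | intermediate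
6 | (1Z,6E)-7-[3,4-bis(tert-butyldimethylsilyloxy)phenyl]-1-methoxy-1-(trimethylsilyloxy)hepta-1,6-diene-3,5-dione (silyl ketene acetal) | CO/C(O[Si](C)(C)C)=C/C(=O)CC(=O)/C=C/c1ccc(O[Si](C)(C)C(C)(C)C)c(O[Si](C)(C)C(C)(C)C)c1 | intermediate
7 | methyl (E)-7-[3,4-bis(tert-butyldimethylsilyloxy)phenyl]-3,5-dioxohept-6-enoate | COC(=O)CC(=O)CC(=O)/C=C/c1ccc(O[Si](C)(C)C(C)(C)C)c(O[Si](C)(C)C(C)(C)C)c1 | intermediate
8 | 6-[(E)-2-[3,4-bis(tert-butyldimethylsilyloxy)phenyl]ethenyl]-4-hydroxy-2H-pyran-2-one | O=c1cc(O)cc(/C=C/c2ccc(O[Si](C)(C)C(C)(C)C)c(O[Si](C)(C)C(C)(C)C)c2)o1 | intermediate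
9 | 6-[(E)-2-[3,4-bis(tert-butyldimethylsilyloxy)phenyl]ethenyl]-4-hydroxy-3-iodo-2H-pyran-2-one | O=c1oc(/C=C/c2ccc(O[Si](C)(C)C(C)(C)C)c(O[Si](C)(C)C(C)(C)C)c2)cc(O)c1I | intermediate
10 | 3,4-dihydroxybenzaldehyde | O=Cc1ccc(O)c(O)c1 | starting material
11 | 3,4-bis(tert-butyldimethylsilyloxy)benzaldehyde | O=Cc1ccc(O[Si](C)(C)C(C)(C)C)c(O[Si](C)(C)C(C)(C)C)c1 | intermediate
12 | [3,4-bis(tert-butyldimethylsilyloxy)phenyl]methanol | OCc1ccc(O[Si](C)(C)C(C)(C)C)c(O[Si](C)(C)C(C)(C)C)c1 | intermediate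
13 | 4-{[3,4-bis(tert-butyldimethylsilyloxy)phenyl]methoxy}-6-[(E)-2-[3,4-bis(tert-butyldimethylsilyloxy)phenyl]ethenyl]-3-iodo-2H-pyran-2-one | O=c1oc(/C=C/c2ccc(O[Si](C)(C)C(C)(C)C)c(O[Si](C)(C)C(C)(C)C)c2)cc(OCc2ccc(O[Si](C)(C)C(C)(C)C)c(O[Si](C)(C)C(C)(C)C)c2)c1I | intermediate
14 | tert-butyl diazoacetate | CC(C)(C)OC(=O)C=[N+]=[N-] | starting material
15 | tert-butyl 2-diazo-2-[4-{[3,4-bis(tert-butyldimethylsilyloxy)phenyl]methoxy}-6-[(E)-2-[3,4-bis(tert-butyldimethylsilyloxy)phenyl]ethenyl]-2-oxo-2H-pyran-3-yl]acetate | CC(C)(C)OC(=O)C(=[N+]=[N-])c1c(OCc2ccc(O[Si](C)(C)C(C)(C)C)c(O[Si](C)(C)C(C)(C)C)c2)cc(/C=C/c2ccc(O[Si](C)(C)C(C)(C)C)c(O[Si](C)(C)C(C)(C)C)c2)oc1=O | intermediate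
16 | tert-butyl (2S,3R)-2-[3,4-bis(tert-butyldimethylsilyloxy)phenyl]-6-[(E)-2-[3,4-bis(tert-butyldimethylsilyloxy)phenyl]ethenyl]-4-oxo-2,3-dihydro-4H-furo[3,2-c]pyran-3-carboxylate (cis) | CC(C)(C)OC(=O)[C@@H]1c2c(cc(/C=C/c3ccc(O[Si](C)(C)C(C)(C)C)c(O[Si](C)(C)C(C)(C)C)c3)oc2=O)O[C@@H]1c1ccc(O[Si](C)(C)C(C)(C)C)c(O[Si](C)(C)C(C)(C)C)c1 | intermediate
17 | tert-butyl (2S,3S)-2-[3,4-bis(tert-butyldimethylsilyloxy)phenyl]-6-[(E)-2-[3,4-bis(tert-butyldimethylsilyloxy)phenyl]ethenyl]-4-oxo-2,3-dihydro-4H-furo[3,2-c]pyran-3-carboxylate (trans) | CC(C)(C)OC(=O)[C@H]1c2c(cc(/C=C/c3ccc(O[Si](C)(C)C(C)(C)C)c(O[Si](C)(C)C(C)(C)C)c3)oc2=O)O[C@@H]1c1ccc(O[Si](C)(C)C(C)(C)C)c(O[Si](C)(C)C(C)(C)C)c1 | intermediate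
18 | (2S,3S)-2-[3,4-bis(tert-butyldimethylsilyloxy)phenyl]-6-[(E)-2-[3,4-bis(tert-butyldimethylsilyloxy)phenyl]ethenyl]-4-oxo-2,3-dihydro-4H-furo[3,2-c]pyran-3-carboxylic acid | OC(=O)[C@H]1c2c(cc(/C=C/c3ccc(O[Si](C)(C)C(C)(C)C)c(O[Si](C)(C)C(C)(C)C)c3)oc2=O)O[C@@H]1c1ccc(O[Si](C)(C)C(C)(C)C)c(O[Si](C)(C)C(C)(C)C)c1 | intermediate
19 | 2,2,6-trimethyl-4H-1,3-dioxin-4-one | CC1=CC(=O)OC(C)(C)O1 | starting material
20 | (2S,3S)-2-[3,4-bis(tert-butyldimethylsilyloxy)phenyl]-6-[(E)-2-[3,4-bis(tert-butyldimethylsilyloxy)phenyl]ethenyl]-4-oxo-2,3-dihydro-4H-furo[3,2-c]pyran-3-carbonyl chloride | ClC(=O)[C@H]1c2c(cc(/C=C/c3ccc(O[Si](C)(C)C(C)(C)C)c(O[Si](C)(C)C(C)(C)C)c3)oc2=O)O[C@@H]1c1ccc(O[Si](C)(C)C(C)(C)C)c(O[Si](C)(C)C(C)(C)C)c1 | intermediate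
21 | lithium 2,2-dimethyl-6-methylidene-6H-1,3-dioxin-4-olate | [Li+].C=C1C=C([O-])OC(C)(C)O1 | intermediate
22 | 6-{2-[(2S,3S)-2-[3,4-bis(tert-butyldimethylsilyloxy)phenyl]-6-[(E)-2-[3,4-bis(tert-butyldimethylsilyloxy)phenyl]ethenyl]-4-oxo-2,3-dihydro-4H-furo[3,2-c]pyran-3-yl]-2-oxoethyl}-2,2-dimethyl-4H-1,3-dioxin-4-one | CC1(C)OC(=O)C=C(CC(=O)[C@H]2c3c(cc(/C=C/c4ccc(O[Si](C)(C)C(C)(C)C)c(O[Si](C)(C)C(C)(C)C)c4)oc3=O)O[C@@H]2c2ccc(O[Si](C)(C)C(C)(C)C)c(O[Si](C)(C)C(C)(C)C)c2)O1 | intermediate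
23 | 5-[(2S,3S)-2-[3,4-bis(tert-butyldimethylsilyloxy)phenyl]-6-[(E)-2-[3,4-bis(tert-butyldimethylsilyloxy)phenyl]ethenyl]-4-oxo-2,3-dihydro-4H-furo[3,2-c]pyran-3-yl]pent-1-ene-1,3,5-trione (acylketene) | O=C=CC(=O)CC(=O)[C@H]1c2c(cc(/C=C/c3ccc(O[Si](C)(C)C(C)(C)C)c(O[Si](C)(C)C(C)(C)C)c3)oc2=O)O[C@@H]1c1ccc(O[Si](C)(C)C(C)(C)C)c(O[Si](C)(C)C(C)(C)C)c1 | intermediate
24 | (2S,3S)-2-[3,4-bis(tert-butyldimethylsilyloxy)phenyl]-6-[(E)-2-[3,4-bis(tert-butyldimethylsilyloxy)phenyl]ethenyl]-3-(4-hydroxy-2-oxo-2H-pyran-6-yl)-2,3-dihydro-4H-furo[3,2-c]pyran-4-one | O=c1cc(O)cc([C@H]2c3c(cc(/C=C/c4ccc(O[Si](C)(C)C(C)(C)C)c(O[Si](C)(C)C(C)(C)C)c4)oc3=O)O[C@@H]2c2ccc(O[Si](C)(C)C(C)(C)C)c(O[Si](C)(C)C(C)(C)C)c2)o1 | intermediate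
25 | hypholomine B, (2S,3S)-2-(3,4-dihydroxyphenyl)-6-[(E)-2-(3,4-dihydroxyphenyl)ethenyl]-3-(4-hydroxy-2-oxo-2H-pyran-6-yl)-2,3-dihydro-4H-furo[3,2-c]pyran-4-one | O=c1cc(O)cc([C@H]2c3c(cc(/C=C/c4ccc(O)c(O)c4)oc3=O)O[C@@H]2c2ccc(O)c(O)c2)o1 | target

Total step count: 13 steps. Longest linear sequence: 11 steps (steps 1–4 and 7–13, from caffeic acid); steps 5 and 6 form the short benzyl alcohol branch.

Steps most likely to fail

Step 9. The insertion itself has close precedent. The weak point is the base equilibration: the ester enolate may expel O1, which here is a pyranonolate and a far better leaving group than a phenoxide, and re-closure would then erode the configuration at C2. The fallback moves the thermodynamic control from C3 to C2. It sets out from 15, which is cyclised with the enantiomeric catalyst, the Rh2(PTTL)4 that leads to 2R, and without any base to give the antipodal cis ester, tert-butyl (2R,3S)-2-Ar-6-[(E)-2-Ar-ethenyl]-4-oxo-2,3-dihydro-4H-furo[3,2-c]pyran-3-carboxylate F1, in which C3 already has the configuration of the target. Trifluoroacetic acid in CH2Cl2 then removes the tert-butyl group to give the cis acid, (2R,3S)-2-Ar-6-[(E)-2-Ar-ethenyl]-4-oxo-2,3-dihydro-4H-furo[3,2-c]pyran-3-carboxylic acid F2. On longer exposure at room temperature the acid ionises the C2–O1 bond reversibly, through the benzylic cation stabilised by the para-silyloxy arene, so that C2 settles trans to the untouched C3. This acid-promoted C2 equilibration is known for 2-(4-oxyaryl)-2,3-dihydrobenzofurans. The fallback comes back to the route at 18 and absorbs step 10.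

Step 8. Oxidative addition and carbon transfer at an iodide flanked by the lactone carbonyl and the benzyloxy group may be slow, so that the diazoacetate is consumed by palladium-carbene decomposition before it couples. The fallback builds the diazo group after the C–C bond. It sets out from 13, which is coupled with the Reformatsky reagent BrZnCH2CO2tBu under Pd2(dba)3 and XPhos in THF (Negishi-type coupling of a zinc ester enolate) to give tert-butyl 2-[4-(Ar-methoxy)-6-[(E)-2-Ar-ethenyl]-2-oxo-2H-pyran-3-yl]acetate F3. Regitz diazo transfer with 4-acetamidobenzenesulfonyl azide and DBU in dry MeCN then returns to the route at 15.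

Step 11. The acid chloride carries an acidic C3 hydrogen, and the basic dienolate may enolise it to a ketene or deprotonate the product at C3, with loss of material through opening of ring F. The fallback replaces the basic enolate by a neutral bis-silyl diene and the ketene closure by a lactonisation, the two operations of steps 2 and 3. It sets out from 18, which is converted into acid chloride 20 as in step 11 and treated without base with diene 4 in CH2Cl2 from −78 °C to rt (Mukaiyama-type acylation of a 1,3-bis(silyl enol ether)). This should give in the flask the silyl ketene acetal (4Z)-1-[(2S,3S)-2-Ar-6-[(E)-2-Ar-ethenyl]-4-oxo-2,3-dihydro-4H-furo[3,2-c]pyran-3-yl]-5-methoxy-5-(trimethylsilyloxy)pent-4-ene-1,3-dione F4. Aqueous NH4Cl work-up should then give methyl 5-[(2S,3S)-2-Ar-6-[(E)-2-Ar-ethenyl]-4-oxo-2,3-dihydro-4H-furo[3,2-c]pyran-3-yl]-3,5-dioxopentanoate F5. DBU (1.0 equiv) with 4 Å molecular sieves in PhMe deprotonates the 1,3-diketone, which is far more acidic than the C3 hydrogen, and closes the 4-hydroxy-2-pyranone with loss of methanol. This returns to the route at 24 and replaces step 12.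

Further compounds
F1 | step 9 | tert-butyl (2R,3S)-2-[3,4-bis(tert-butyldimethylsilyloxy)phenyl]-6-[(E)-2-[3,4-bis(tert-butyldimethylsilyloxy)phenyl]ethenyl]-4-oxo-2,3-dihydro-4H-furo[3,2-c]pyran-3-carboxylate (cis) | CC(C)(C)OC(=O)[C@H]1c2c(cc(/C=C/c3ccc(O[Si](C)(C)C(C)(C)C)c(O[Si](C)(C)C(C)(C)C)c3)oc2=O)O[C@H]1c1ccc(O[Si](C)(C)C(C)(C)C)c(O[Si](C)(C)C(C)(C)C)c1
F2 | step 9 | (2R,3S)-2-[3,4-bis(tert-butyldimethylsilyloxy)phenyl]-6-[(E)-2-[3,4-bis(tert-butyldimethylsilyloxy)phenyl]ethenyl]-4-oxo-2,3-dihydro-4H-furo[3,2-c]pyran-3-carboxylic acid (cis) | OC(=O)[C@H]1c2c(cc(/C=C/c3ccc(O[Si](C)(C)C(C)(C)C)c(O[Si](C)(C)C(C)(C)C)c3)oc2=O)O[C@H]1c1ccc(O[Si](C)(C)C(C)(C)C)c(O[Si](C)(C)C(C)(C)C)c1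
F3 | step 8 | tert-butyl 2-[4-{[3,4-bis(tert-butyldimethylsilyloxy)phenyl]methoxy}-6-[(E)-2-[3,4-bis(tert-butyldimethylsilyloxy)phenyl]ethenyl]-2-oxo-2H-pyran-3-yl]acetate | CC(C)(C)OC(=O)Cc1c(OCc2ccc(O[Si](C)(C)C(C)(C)C)c(O[Si](C)(C)C(C)(C)C)c2)cc(/C=C/c2ccc(O[Si](C)(C)C(C)(C)C)c(O[Si](C)(C)C(C)(C)C)c2)oc1=O
F4 | step 11 | (4Z)-1-[(2S,3S)-2-[3,4-bis(tert-butyldimethylsilyloxy)phenyl]-6-[(E)-2-[3,4-bis(tert-butyldimethylsilyloxy)phenyl]ethenyl]-4-oxo-2,3-dihydro-4H-furo[3,2-c]pyran-3-yl]-5-methoxy-5-(trimethylsilyloxy)pent-4-ene-1,3-dione | CO/C(O[Si](C)(C)C)=C/C(=O)CC(=O)[C@H]1c2c(cc(/C=C/c3ccc(O[Si](C)(C)C(C)(C)C)c(O[Si](C)(C)C(C)(C)C)c3)oc2=O)O[C@@H]1c1ccc(O[Si](C)(C)C(C)(C)C)c(O[Si](C)(C)C(C)(C)C)c1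
F5 | step 11 | methyl 5-[(2S,3S)-2-[3,4-bis(tert-butyldimethylsilyloxy)phenyl]-6-[(E)-2-[3,4-bis(tert-butyldimethylsilyloxy)phenyl]ethenyl]-4-oxo-2,3-dihydro-4H-furo[3,2-c]pyran-3-yl]-3,5-dioxopentanoate | COC(=O)CC(=O)CC(=O)[C@H]1c2c(cc(/C=C/c3ccc(O[Si](C)(C)C(C)(C)C)c(O[Si](C)(C)C(C)(C)C)c3)oc2=O)O[C@@H]1c1ccc(O[Si](C)(C)C(C)(C)C)c(O[Si](C)(C)C(C)(C)C)c1
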